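Late in the two earlier runs, from 80.0 min to 120 min, the part of the starting material not yet turned into target falls, and we reckon this flask by the lifetime of that fall.

| flask | starting material | reagent in the second phase | remark | time | volume of the second phase over the first |
|---|---|---|---|---|---|
| autumn | 0.0094 M | 1.5 equiv | run made earlier |  |  |
| summer | 0.021 M | 1.5 equiv | run made earlier |  |  |
| flask | 0.014 M | 1.50 equiv |  | 3.0 h | 2.0 |

- autumn (time / min: target / %, starting material / %): 6.00: 1.2, 101.3; 15.0: 1.7, 99.0; 30.0: 1.7, 98.2; 50.0: 3.9, 96.0; 60.0: 4.4, 94.1; 80.0: 9.0, 91.0; 120: 15.6, 82.7
- summer (time / min: target / %, starting material / %): 6.00: 1.1, 100.8; 15.0: 0, 97.8; 30.0: 3.0, 95.7; 50.0: 10.0, 93.8; 60.0: 12.1, 87.1; 80.0: 15.6, 82.9; 120: 24.7, 71.2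

(scatter of a reading: 1 percentage point)

- in the second phase: reagent in the second phase; everything else is in the first
- charges count per volume of the first phase; a concentration in a rate is the amount of a species over the volume of its own phase; every rate counts per litre of the first phase
- what was read earlier has a scatter of 1 percentage point, one standard deviation
- the earlier runs hold the two phases in the same ratio of volumes as the flask asked about

- zeta: doubling the transfer coefficient of the reagent in the second phase, all else as stated
- delta: doubling the amount of reagent in the second phase, all else as stated

* amount of target at 3.0 h, in percent of the starting material charged
* the change that raises the amount of target at 3.0 h, in percent of the starting material charged most ("none" if none brings more than 2 percentage points) (zeta / delta / none)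
* amount of target at 3.0 h, in percent of the starting material charged, after delta

The target column gives a time of 531 min in the autumn run and 351 min in the summer run. Carried back to zero target, these late lines leave lags of 29.9 min and 20.5 min. The flask's [starting material] of 0.014 M lies close to the geometric mean of the two runs, 0.0140 M. We therefore take the geometric mean 432 min as the lifetime to target, the time in which the part not yet target falls by a factor e after the lag, a pseudo-first-order reading. With the mean lag of 25.2 min, the time of 3.0 h stands 0.358 lifetimes past the lag, which gives 30.1 % target.

The starting-material column, read independently the same way, gives a lifetime of 332 min and a lag of 35.6 min, so we reckon 35.3 % of the charge lost from that column. The two ways part by 5.2 percentage points. The second one cheats as a measure of target: at the last readings 1.7 points (autumn) and 4.1 points (summer) stand in neither column, more in the summer run than in the autumn run, though each reading carries a scatter of 1 point. We commit to 30.1 %.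

Both runs held 1.5 equiv, so reagent rose with starting material. A pseudo-first-order lifetime does not depend on its substrate's own concentration, so we read the exponent with which the lifetime shortens from the autumn run to the summer run, 0.517, as the reagent's. Doubling the reagent, lag held, shortens the lifetime to 302 min and gives 40.1 %.

The forecast gives 29 % (25 % to 33 %), names delta and puts target after it at 50 % (42 % to 57 %), reasoning that “Doubling the reagent doubles the driving force”. Its figure after delta is higher than our 40.1 %.

The flask gives 27.1 % target. The best change is delta, worth 10 points against 2.5 points for zeta, and it brings target to 37.5 %.

    reagent in the reaction phase ⇌ reagent in the second phase, rate k1*([reagent in the reaction phase] - [reagent in the second phase]/K1) per volume of the first phase (partition coefficient = 0.350, kL = 0.580 h⁻¹)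
    starting material + reagent in the reaction phase → target (k = 17.0 M⁻¹ h⁻¹)
    reagent in the reaction phase + target → over-reacted product (k = 11.0 M⁻¹ h⁻¹)
    reagent in the reaction phase + target → over-reaction product (k = 4.10 M⁻¹ h⁻¹)

The same flask read at 50 min stands 0.0574 lifetimes past the lag, which puts target at 5.58 %, and that flask holds 6.34 % target.

(The data were generated by integration with constants of no real substance; scatter was added.)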